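**Strategy.** The lactone C3–CH2(ring C) bond is disconnected, giving a ring C/ring D benzylic bromide and a ring A/ring B β-benzyl-γ-butyrolactone. The route rests on the syn arm of ring C: its CH2OH carbon is a lone carbon on the ring C methine of a ring C–CH–CH(OH)–ring D unit, so it is brought in as CO. Carbonylative ring expansion of the (R,R)-trans-stilbene oxide of rings C and D makes the methine–carbonyl bond, the oxetanone ring and the methine stereocentre in one operation; hydride then opens the cis β-lactone to the syn 1,3-diol. The precursor is the trans epoxide with an ortho-benzyloxy ring C and a pivaloyloxy ring D.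

Key step: step 7

Remark on the chemistry: CIP analysis of the target gives a (3S,4S)-trans lactone, a syn arm on ring C (methine R, carbinol S) and an anti arm on ring B (methine S, carbinol S), so the two arms are diastereomeric and the anti arm is set by an anti-aldol reaction, not from a trans epoxide; rings are lettered A (outer ring of the anti arm), B (inner ring on lactone C4), C (inner ring on lactone C3) and D (outer ring of the syn arm).

## Route

**Ring C/ring D fragment**

Step 1
Reactants: 1 5-bromovanillin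
Product: 2 4-(benzyloxy)-3-bromo-5-methoxybenzaldehyde
Conditions: BnBr, K2CO3, DMF, 60 °C
Reagents that add atoms: benzyl bromide, BrCc1ccccc1
Why: Williamson etherification of the acidic, hindered phenol under carbonate base leaves the aldehyde and the aryl bromide untouched.

Step 2
Reactants: 2 4-(benzyloxy)-3-bromo-5-methoxybenzaldehyde
Product: 3 [4-(benzyloxy)-3-bromo-5-methoxyphenyl]methanol
Conditions: NaBH4, MeOH–THF, 0 °C
Reagents that add atoms: none
Why: Borohydride reduction of an aromatic aldehyde to the benzylic alcohol is chemoselective beside the aryl bromide and the benzyl ether.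

Step 3
Reactants: 3 [4-(benzyloxy)-3-bromo-5-methoxyphenyl]methanol
Product: 4 tert-butyldimethylsilyl ether of 3
Conditions: t-BuMe2SiCl, imidazole, DMF, rt
Reagents that add atoms: tert-butyldimethylsilyl chloride, CC(C)(C)[Si](C)(C)Cl
Why: Imidazole-promoted silylation masks the primary alcohol through the Heck, epoxidation, carbonylation and hydride steps.

Step 4
Reactants: 5 2-methoxy-4-vinylphenol
Product: 6 2-methoxy-4-vinylphenyl pivalate
Conditions: t-BuCOCl, Et3N, DMAP (cat.), CH2Cl2, 0 °C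
Reagents that add atoms: pivaloyl chloride, CC(C)(C)C(=O)Cl
Why: Acylation of the phenol gives a hindered aryl ester that, unlike an acetate, should survive the amine base of the Heck step and the aqueous carbonate of the epoxidation while still deactivating ring D.

Step 5
Reactants: 4 ring C aryl bromide silyl ether; 6 2-methoxy-4-vinylphenyl pivalate
Product: 7 (E)-stilbene of rings C and D
Conditions: Pd(OAc)2 (5 mol%), P(o-tol)3 (10 mol%), Et3N, DMF, 100 °C
Reagents that add atoms: none
Why: Heck reaction, in which oxidative addition of the aryl bromide to zerovalent palladium, syn carbopalladation at the terminal alkene carbon and syn β-hydride elimination should deliver the (E)-alkene.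

Step 6
Reactants: 7 (E)-stilbene of rings C and D
Product: 8 (2R,3R)-trans-stilbene oxide of rings C and D
Conditions: D-fructose-derived Shi ketone (0.3 equiv), Oxone (2KHSO5·KHSO4·K2SO4), K2CO3, Bu4NHSO4, Na2B4O7–Na2EDTA buffer, MeCN–dimethoxymethane, 0 °C
Reagents that add atoms: potassium peroxymonosulfate, [K+].[O-]S(=O)(=O)OO
Why: Shi epoxidation, in which the chiral dioxirane transfers oxygen to the trans-disubstituted alkene through a spiro transition state, the mode that gives (R,R)-epoxides from trans-stilbenes, so both stereocentres are set by the catalyst.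

Step 7
Reactants: 8 (2R,3R)-trans-stilbene oxide of rings C and D
Product: 9 cis-(3S,4S)-3-(ring C aryl)-4-(ring D aryl)oxetan-2-one
Conditions: [(salph)Al(THF)2][Co(CO)4] (5 mol%; salph = N,N'-o-phenylenebis(3,5-di-tert-butylsalicylideneimine) dianion), CO (60 atm), THF, 50 °C
Reagents that add atoms: carbon monoxide, [C-]#[O+]
Why: This is the Lewis-acid/tetracarbonylcobaltate ring-expanding carbonylation of epoxides, which converts trans-2,3-disubstituted epoxides into cis β-lactones. The aluminium cation binds the epoxide oxygen, [Co(CO)4]− opens the ring by backside attack at the ring C benzylic carbon, CO migratory insertion converts the alkylcobalt into an acylcobalt, and the aluminium alkoxide on the ring D carbon attacks the acyl carbon to close the oxetan-2-one (4-exo-trig) and release the cobaltate. The new stereocentre, the ring C methine (S in the lactone), is set by the epoxide configuration through this single inversion, and the ring D carbinol carbon keeps its C–O bond and configuration, so the trans epoxide should give only the cis lactone. The step needs regioselection between two benzylic carbons, which has no direct precedent: the ortho-benzyloxy group lets the ring C carbon carry more positive charge in the loose SN2 transition state, whereas the pivaloyloxy group, a much weaker donor than an ether, disfavours opening next to ring D. It also needs CO capture to outrun Lewis-acid-induced rearrangement to carbonyl compounds, which high CO pressure and an ether solvent support.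

Step 8
Reactants: 9 cis-β-lactone of rings C and D
Product: 10 syn-(1S,2R)-1,3-diol with free ring D phenol
Conditions: LiAlH4, THF, −20 to 0 °C; aqueous potassium sodium tartrate work-up
Reagents that add atoms: none
Why: Hydride reduction of the β-lactone by acyl–oxygen cleavage touches neither stereocentre, so the cis lactone should become the syn 1,3-diol, and the same reagent removes the pivalate.

Step 9
Reactants: 10 syn diol with free ring D phenol
Product: 11 syn diol with ring D benzyl ether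
Conditions: BnBr, K2CO3, DMF, rt
Reagents that add atoms: benzyl bromide, BrCc1ccccc1
Why: Williamson etherification under carbonate base is selective for the phenol because only the phenol is deprotonated.

Step 10
Reactants: 11 syn diol with ring D benzyl ether
Product: 12 cis-(4S,5R)-4,5-diaryl-2,2-dimethyl-1,3-dioxane
Conditions: 2-methoxypropene, PPTS (cat.), CH2Cl2, 0 °C
Reagents that add atoms: 2-methoxypropene, COC(C)=C
Why: Acid-catalysed acetalisation with an enol ether closes the isopropylidene acetal on the 1,3-diol under conditions mild enough for the benzylic carbinol, and no stereocentre is affected.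

Step 11
Reactants: 12 ring C/D acetonide silyl ether
Product: 13 ring C/D acetonide benzylic alcohol
Conditions: Bu4NF, THF, 0 °C to rt
Reagents that add atoms: none
Why: Fluoride-mediated desilylation cleaves the primary silyl ether and leaves the acetonide and the benzyl ethers intact.

Step 12
Reactants: 13 ring C/D acetonide benzylic alcohol
Product: 14 ring C/D acetonide benzylic bromide
Conditions: CBr4, PPh3, CH2Cl2, 0 °C
Reagents that add atoms: carbon tetrabromide, BrC(Br)(Br)Br
Why: Appel reaction converts the primary benzylic alcohol into the bromide under neutral conditions that the acetonide tolerates.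

**Ring A/ring B fragment**

Step 13
Reactants: 3 [4-(benzyloxy)-3-bromo-5-methoxyphenyl]methanol
Product: 15 2-(benzyloxy)-1-bromo-5-(bromomethyl)-3-methoxybenzene
Conditions: PBr3, CH2Cl2, 0 °C
Reagents that add atoms: phosphorus tribromide, BrP(Br)Br
Why: Bromide displaces the phosphite ester of the benzylic alcohol (SN2), the standard conversion of a benzylic alcohol into its bromide.

Step 14
Reactants: 16 (S)-4-benzyl-1,3-oxazolidin-2-one; 17 4-(tert-butoxy)-4-oxobutanoic acid
Product: 19 tert-butyl 4-[(4S)-4-benzyl-2-oxo-1,3-oxazolidin-3-yl]-4-oxobutanoate, via mixed pivalic anhydride 18 (not isolated)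
Conditions: t-BuCOCl, Et3N, THF, −20 °C; then 16, LiCl, rt
Reagents that add atoms: none
Why: Mixed-anhydride N-acylation of the oxazolidinone takes place at the unhindered succinyl carbonyl of the anhydride.

Step 15
Reactants: 19 succinyl oxazolidinone; 15 ring B benzylic bromide
Product: 21 (3S)-3-benzylated succinyl oxazolidinone, via sodium Z-enolate 20 (not isolated)
Conditions: NaN(SiMe3)2, THF, −78 °C; then 15, −78 to −40 °C
Reagents that add atoms: none
Why: Evans asymmetric alkylation, in which the chelated Z-enolate is alkylated on the face opposite the auxiliary benzyl group, should set the (S) centre that becomes lactone C4.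

Step 16
Reactants: 21 (3S)-3-benzylated succinyl oxazolidinone
Product: 23 (4S)-4-[4-(benzyloxy)-3-bromo-5-methoxybenzyl]oxolan-2-one, via hydroxy ester 22 (not isolated)
Conditions: LiBH4, MeOH (1 equiv), THF, 0 °C; then p-TsOH·H2O (cat.), toluene, 60 °C
Reagents that add atoms: none
Why: Reductive cleavage of the N-acyloxazolidinone spares the tert-butyl ester, and acid-catalysed lactonisation of the γ-hydroxy ester (5-exo-trig acyl substitution) closes the butyrolactone without touching the stereocentre.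

Step 17
Reactants: 23 ring B bromo lactone
Product: 24 tert-butyl arylacetate of ring B
Conditions: BrZnCH2CO2t-Bu (from BrCH2CO2t-Bu and Zn, THF), Pd(dba)2 (2 mol%), P(t-Bu)3 (2 mol%), THF, rt
Reagents that add atoms: (2-tert-butoxy-2-oxoethyl)zinc bromide, CC(C)(C)OC(=O)C[Zn]Br
Why: Negishi-type palladium-catalysed α-arylation of a Reformatsky reagent couples the aryl bromide under neutral conditions that the lactone tolerates.

Step 18
Reactants: 24 tert-butyl arylacetate of ring B
Product: 25 arylacetic acid of ring B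
Conditions: CF3CO2H–CH2Cl2 (1:4), 0 °C to rt
Reagents that add atoms: none
Why: Acidolysis of the tert-butyl ester (E1 loss of isobutylene) frees the acid, and the lactone and the aryl benzyl ether should withstand brief exposure to dilute acid.

Step 19
Reactants: 25 arylacetic acid of ring B; 16 (S)-4-benzyl-1,3-oxazolidin-2-one
Product: 27 N-arylacetyl oxazolidinone of ring B, via mixed pivalic anhydride 26 (not isolated)
Conditions: t-BuCOCl, Et3N, THF, −20 °C; then 16, LiCl, −20 °C to rt
Reagents that add atoms: none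
Why: Mixed-anhydride N-acylation under amine/LiCl conditions avoids strong base and so spares the lactone.

Step 20
Reactants: 27 N-arylacetyl oxazolidinone of ring B; 28 4-(benzyloxy)-3-methoxybenzaldehyde
Product: 30 anti-(2R,3S)-aldol adduct, via trimethylsilyl ether 29 (not isolated)
Conditions: MgCl2 (0.2 equiv), Et3N, Me3SiCl, EtOAc, rt; then Et3N·3HF, THF, rt
Reagents that add atoms: none
Why: Magnesium-halide-catalysed direct anti-aldol reaction of an N-acyloxazolidinone (Evans anti-aldol), in which the chelated Z-enolate adds anti-selectively to the non-enolisable aldehyde on the face opposite the auxiliary benzyl group and silylation of the aldolate blocks retro-aldol, should set the ring B methine (2R in the imide) and the ring A carbinol (3S).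

Step 21
Reactants: 30 anti-aldol adduct
Product: 31 anti-(1S,2S)-1,3-diol of rings A and B on the lactone
Conditions: NaBH4, THF–H2O (4:1), 0 °C to rt
Reagents that add atoms: none
Why: Borohydride reduction of the activated exocyclic imide carbonyl (reductive removal of the Evans auxiliary) should be faster than reduction of the γ-lactone and leaves both stereocentres untouched.

Step 22
Reactants: 31 anti diol of rings A and B
Product: 32 trans-(4S,5S)-4,5-diaryl-2,2-dimethyl-1,3-dioxane on the lactone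
Conditions: 2-methoxypropene, PPTS (cat.), CH2Cl2, 0 °C
Reagents that add atoms: 2-methoxypropene, COC(C)=C
Why: Acid-catalysed acetalisation with an enol ether closes the isopropylidene acetal on the 1,3-diol without affecting any stereocentre.

**Union and end game**

Step 23
Reactants: 32 ring A/B acetonide lactone; 14 ring C/D acetonide benzylic bromide
Product: 34 (3S,4S)-trans-3,4-dibenzyl lactone, bis-acetonide tetrabenzyl ether, via lithium enolate 33 (not isolated)
Conditions: LiN(SiMe3)2, THF, −78 °C; then 14, DMPU, −78 to −30 °C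
Reagents that add atoms: none
Why: Alkylation of the lactone enolate with the benzylic bromide occurs anti to the C4 substituent (1,2-induction in the five-membered enolate), which should give the trans lactone with the new C3 centre S.

Step 24
Reactants: 34 bis-acetonide tetrabenzyl ether
Product: 35 tetra-O-benzyl tetraol
Conditions: AcOH–H2O–THF (3:1:1), 40 °C
Reagents that add atoms: none
Why: Acid-catalysed acetal hydrolysis proceeds through the tertiary oxocarbenium ion at the isopropylidene carbon, a pathway much faster than ionisation of the benzylic C–O bonds, and should release both diols.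

Step 25
Reactants: 35 tetra-O-benzyl tetraol
Product: 36 CNP0113972.1
Conditions: H2 (1 atm), 10% Pd/C, EtOAc–EtOH, rt
Reagents that add atoms: none
Why: Catalytic hydrogenolysis of the four aryl benzyl ethers under neutral conditions should spare the secondary benzylic alcohols and the lactone.

## Compound list

1 | 5-bromovanillin (3-bromo-4-hydroxy-5-methoxybenzaldehyde) | COc1cc(C=O)cc(Br)c1O | starting material
2 | 4-(benzyloxy)-3-bromo-5-methoxybenzaldehyde | COc1cc(C=O)cc(Br)c1OCc1ccccc1 | intermediate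
3 | [4-(benzyloxy)-3-bromo-5-methoxyphenyl]methanol | COc1cc(CO)cc(Br)c1OCc1ccccc1 | intermediate
4 | {[4-(benzyloxy)-3-bromo-5-methoxybenzyl]oxy}(tert-butyl)dimethylsilane | COc1cc(CO[Si](C)(C)C(C)(C)C)cc(Br)c1OCc1ccccc1 | intermediate
5 | 2-methoxy-4-vinylphenol | COc1cc(C=C)ccc1O | starting material
6 | 2-methoxy-4-vinylphenyl pivalate | COc1cc(C=C)ccc1OC(=O)C(C)(C)C | intermediate
7 | 4-[(E)-2-{2-(benzyloxy)-3-methoxy-5-[(tert-butyldimethylsilyloxy)methyl]phenyl}ethenyl]-2-methoxyphenyl pivalate | CC(C)(C)[Si](C)(C)OCc1cc(OC)c(OCc2ccccc2)c(/C=C/c2ccc(OC(=O)C(C)(C)C)c(OC)c2)c1 | intermediate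
8 | 4-[(2R,3R)-3-{2-(benzyloxy)-3-methoxy-5-[(tert-butyldimethylsilyloxy)methyl]phenyl}oxiran-2-yl]-2-methoxyphenyl pivalate (trans epoxide) | CC(C)(C)[Si](C)(C)OCc1cc(OC)c(OCc2ccccc2)c([C@H]2O[C@@H]2c2ccc(OC(=O)C(C)(C)C)c(OC)c2)c1 | intermediate
9 | (3S,4S)-3-{2-(benzyloxy)-3-methoxy-5-[(tert-butyldimethylsilyloxy)methyl]phenyl}-4-[3-methoxy-4-(pivaloyloxy)phenyl]oxetan-2-one (cis) | CC(C)(C)[Si](C)(C)OCc1cc(OC)c(OCc2ccccc2)c([C@@H]2C(=O)O[C@@H]2c2ccc(OC(=O)C(C)(C)C)c(OC)c2)c1 | intermediate
10 | (1S,2R)-2-{2-(benzyloxy)-3-methoxy-5-[(tert-butyldimethylsilyloxy)methyl]phenyl}-1-(4-hydroxy-3-methoxyphenyl)propane-1,3-diol (syn) | CC(C)(C)[Si](C)(C)OCc1cc(OC)c(OCc2ccccc2)c([C@H](CO)[C@H](O)c2ccc(O)c(OC)c2)c1 | intermediate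
11 | (1S,2R)-1-[4-(benzyloxy)-3-methoxyphenyl]-2-{2-(benzyloxy)-3-methoxy-5-[(tert-butyldimethylsilyloxy)methyl]phenyl}propane-1,3-diol (syn) | CC(C)(C)[Si](C)(C)OCc1cc(OC)c(OCc2ccccc2)c([C@H](CO)[C@H](O)c2ccc(OCc3ccccc3)c(OC)c2)c1 | intermediate
12 | (4S,5R)-4-[4-(benzyloxy)-3-methoxyphenyl]-5-{2-(benzyloxy)-3-methoxy-5-[(tert-butyldimethylsilyloxy)methyl]phenyl}-2,2-dimethyl-1,3-dioxane (cis) | CC1(C)OC[C@@H](c2cc(CO[Si](C)(C)C(C)(C)C)cc(OC)c2OCc2ccccc2)[C@@H](c2ccc(OCc3ccccc3)c(OC)c2)O1 | intermediate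
13 | {4-(benzyloxy)-3-[(4S,5R)-4-(4-benzyloxy-3-methoxyphenyl)-2,2-dimethyl-1,3-dioxan-5-yl]-5-methoxyphenyl}methanol | CC1(C)OC[C@@H](c2cc(CO)cc(OC)c2OCc2ccccc2)[C@@H](c2ccc(OCc3ccccc3)c(OC)c2)O1 | intermediate
14 | (4S,5R)-4-[4-(benzyloxy)-3-methoxyphenyl]-5-[2-(benzyloxy)-5-(bromomethyl)-3-methoxyphenyl]-2,2-dimethyl-1,3-dioxane | CC1(C)OC[C@@H](c2cc(CBr)cc(OC)c2OCc2ccccc2)[C@@H](c2ccc(OCc3ccccc3)c(OC)c2)O1 | intermediate
15 | 2-(benzyloxy)-1-bromo-5-(bromomethyl)-3-methoxybenzene | COc1cc(CBr)cc(Br)c1OCc1ccccc1 | intermediate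
16 | (S)-4-benzyl-1,3-oxazolidin-2-one | O=C1N[C@@H](Cc2ccccc2)CO1 | starting material
17 | 4-(tert-butoxy)-4-oxobutanoic acid (mono-tert-butyl succinate) | CC(C)(C)OC(=O)CCC(=O)O | starting material
18 | 4-(tert-butoxy)-4-oxobutanoic pivalic anhydride | CC(C)(C)OC(=O)CCC(=O)OC(=O)C(C)(C)C | intermediate
19 | tert-butyl 4-[(4S)-4-benzyl-2-oxo-1,3-oxazolidin-3-yl]-4-oxobutanoate | CC(C)(C)OC(=O)CCC(=O)N1[C@@H](Cc2ccccc2)COC1=O | intermediate
20 | sodium (Z)-enolate of 19 | [Na+].CC(C)(C)OC(=O)C/C=C(\[O-])N1[C@@H](Cc2ccccc2)COC1=O | intermediate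
21 | tert-butyl (3S)-3-[4-(benzyloxy)-3-bromo-5-methoxybenzyl]-4-[(4S)-4-benzyl-2-oxo-1,3-oxazolidin-3-yl]-4-oxobutanoate | CC(C)(C)OC(=O)C[C@H](Cc1cc(OC)c(OCc2ccccc2)c(Br)c1)C(=O)N1[C@@H](Cc2ccccc2)COC1=O | intermediate
22 | tert-butyl (3S)-3-[4-(benzyloxy)-3-bromo-5-methoxybenzyl]-4-hydroxybutanoate | CC(C)(C)OC(=O)C[C@H](Cc1cc(OC)c(OCc2ccccc2)c(Br)c1)CO | intermediate
23 | (4S)-4-[4-(benzyloxy)-3-bromo-5-methoxybenzyl]oxolan-2-one | COc1cc(C[C@@H]2COC(=O)C2)cc(Br)c1OCc1ccccc1 | intermediate
24 | tert-butyl 2-[2-(benzyloxy)-3-methoxy-5-{[(3S)-5-oxooxolan-3-yl]methyl}phenyl]acetate | COc1cc(C[C@@H]2COC(=O)C2)cc(CC(=O)OC(C)(C)C)c1OCc1ccccc1 | intermediate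
25 | 2-[2-(benzyloxy)-3-methoxy-5-{[(3S)-5-oxooxolan-3-yl]methyl}phenyl]acetic acid | COc1cc(C[C@@H]2COC(=O)C2)cc(CC(=O)O)c1OCc1ccccc1 | intermediate
26 | mixed pivalic anhydride of 25 | COc1cc(C[C@@H]2COC(=O)C2)cc(CC(=O)OC(=O)C(C)(C)C)c1OCc1ccccc1 | intermediate
27 | (4S)-4-benzyl-3-{2-[2-(benzyloxy)-3-methoxy-5-{[(3S)-5-oxooxolan-3-yl]methyl}phenyl]acetyl}-1,3-oxazolidin-2-one | COc1cc(C[C@@H]2COC(=O)C2)cc(CC(=O)N2[C@@H](Cc3ccccc3)COC2=O)c1OCc1ccccc1 | intermediate
28 | 4-(benzyloxy)-3-methoxybenzaldehyde | COc1cc(C=O)ccc1OCc1ccccc1 | starting material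
29 | trimethylsilyl ether of 30 | COc1cc([C@@H](O[Si](C)(C)C)[C@H](C(=O)N2[C@@H](Cc3ccccc3)COC2=O)c2cc(C[C@@H]3COC(=O)C3)cc(OC)c2OCc2ccccc2)ccc1OCc1ccccc1 | intermediate
30 | (4S)-4-benzyl-3-{(2R,3S)-3-[4-(benzyloxy)-3-methoxyphenyl]-2-[2-(benzyloxy)-3-methoxy-5-{[(3S)-5-oxooxolan-3-yl]methyl}phenyl]-3-hydroxypropanoyl}-1,3-oxazolidin-2-one (anti) | COc1cc([C@@H](O)[C@H](C(=O)N2[C@@H](Cc3ccccc3)COC2=O)c2cc(C[C@@H]3COC(=O)C3)cc(OC)c2OCc2ccccc2)ccc1OCc1ccccc1 | intermediate
31 | (4S)-4-{4-(benzyloxy)-3-[(1S,2S)-1-(4-benzyloxy-3-methoxyphenyl)-1,3-dihydroxypropan-2-yl]-5-methoxybenzyl}oxolan-2-one (anti) | COc1cc([C@@H](O)[C@H](CO)c2cc(C[C@@H]3COC(=O)C3)cc(OC)c2OCc2ccccc2)ccc1OCc1ccccc1 | intermediate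
32 | (4S)-4-{4-(benzyloxy)-3-[(4S,5S)-4-(4-benzyloxy-3-methoxyphenyl)-2,2-dimethyl-1,3-dioxan-5-yl]-5-methoxybenzyl}oxolan-2-one (trans dioxane) | CC1(C)OC[C@H](c2cc(C[C@@H]3COC(=O)C3)cc(OC)c2OCc2ccccc2)[C@@H](c2ccc(OCc3ccccc3)c(OC)c2)O1 | intermediate
33 | lithium enolate of 32 | [Li+].CC1(C)OC[C@H](c2cc(C[C@@H]3COC([O-])=C3)cc(OC)c2OCc2ccccc2)[C@@H](c2ccc(OCc3ccccc3)c(OC)c2)O1 | intermediate
34 | (3S,4S)-3-{4-(benzyloxy)-3-[(4S,5R)-4-(4-benzyloxy-3-methoxyphenyl)-2,2-dimethyl-1,3-dioxan-5-yl]-5-methoxybenzyl}-4-{4-(benzyloxy)-3-[(4S,5S)-4-(4-benzyloxy-3-methoxyphenyl)-2,2-dimethyl-1,3-dioxan-5-yl]-5-methoxybenzyl}oxolan-2-one | CC1(C)OC[C@H](c2cc(C[C@@H]3COC(=O)[C@H]3Cc3cc(OC)c(OCc4ccccc4)c([C@@H]4COC(C)(C)O[C@@H]4c4ccc(OCc5ccccc5)c(OC)c4)c3)cc(OC)c2OCc2ccccc2)[C@@H](c2ccc(OCc3ccccc3)c(OC)c2)O1 | intermediate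
35 | (3S,4S)-3-{4-(benzyloxy)-3-[(1S,2R)-1-(4-benzyloxy-3-methoxyphenyl)-1,3-dihydroxypropan-2-yl]-5-methoxybenzyl}-4-{4-(benzyloxy)-3-[(1S,2S)-1-(4-benzyloxy-3-methoxyphenyl)-1,3-dihydroxypropan-2-yl]-5-methoxybenzyl}oxolan-2-one | COc1cc([C@@H](O)[C@H](CO)c2cc(C[C@@H]3COC(=O)[C@H]3Cc3cc(OC)c(OCc4ccccc4)c([C@H](CO)[C@H](O)c4ccc(OCc5ccccc5)c(OC)c4)c3)cc(OC)c2OCc2ccccc2)ccc1OCc1ccccc1 | intermediate
36 | CNP0113972.1: (3S,4S)-3-{3-[(1S,2R)-1,3-dihydroxy-1-(4-hydroxy-3-methoxyphenyl)propan-2-yl]-4-hydroxy-5-methoxybenzyl}-4-{3-[(1S,2S)-1,3-dihydroxy-1-(4-hydroxy-3-methoxyphenyl)propan-2-yl]-4-hydroxy-5-methoxybenzyl}oxolan-2-one | COc1cc([C@@H](O)[C@H](CO)c2cc(C[C@@H]3COC(=O)[C@H]3Cc3cc(OC)c(O)c([C@H](CO)[C@H](O)c4ccc(O)c(OC)c4)c3)cc(OC)c2O)ccc1O | target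

## Step count and risks

Total step count: 25.
Longest linear sequence: 14 steps, from 1 to 36 through either arm (steps 1, 2, 3, 5–12, 23–25 or steps 1, 2, 13, 15–25).

The three steps most likely to fail:

**Step 7.** The cobaltate may open the epoxide at the ring D benzylic carbon, which gives the regioisomeric lactone. Ionisation to an open benzylic cation may erase the inversion, or the Lewis acid may trigger a 1,2-shift to carbonyl compounds before CO is captured. The fallback builds the syn arm by an aldol reaction with no epoxide; it sets out from 4 and comes back at 11, bypassing steps 4 to 9. Bromide 4 is coupled with BrZnCH2CO2Et under Pd(dba)2/P(t-Bu)3 catalysis to give the ethyl arylacetate F1. Saponification (LiOH, THF–H2O) gives the arylacetic acid F2. Pivaloyl chloride/Et3N converts it into the mixed pivalic anhydride F3 (not isolated), which acylates 16 in the presence of LiCl to give the N-arylacetyl oxazolidinone F4. Bu2BOTf/i-Pr2NEt (CH2Cl2, 0 °C) forms the dibutylboron Z-enolate F5 (not isolated), which adds to aldehyde 28 at −78 °C through a chair transition state to give the boron aldolate F6 (not isolated). Oxidative work-up (H2O2, pH 7 buffer) should then give the Evans syn-aldol adduct F7 with the (2S,3S) configuration. LiBH4 (MeOH, THF, 0 °C) removes the auxiliary and delivers diol 11.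

**Step 20.** The α-aryl acyl group may give low anti/syn or facial selectivity, the electron-rich aldehyde may add slowly, and retro-aldol equilibration may occur before the aldolate is silylated. The fallback replaces the aldol reaction by an allylboration followed by oxidative cleavage; it sets out from 23 and comes back at 31. Stille coupling of 23 with tributyl(vinyl)stannane (Pd(PPh3)4, toluene, 100 °C) gives the styrene F8. Cross-metathesis with allylboronic acid pinacol ester (second-generation Grubbs catalyst, CH2Cl2, 40 °C) gives the (E)-3-arylallyl boronate F9. Allylboration of aldehyde 28 catalysed by the chiral phosphoric acid (S)-TRIP (toluene, −30 °C) passes through a chair transition state in which the E geometry becomes the anti relationship; the (S) antipode of the catalyst is the one expected to give the S carbinol. This gives the pinacol borate F10 (not isolated), which is hydrolysed on work-up to the anti homoallylic alcohol F11. OsO4 (cat.)/NaIO4 with 2,6-lutidine (dioxane–H2O) cleaves the vinyl group to the aldehyde F12 (not isolated), which NaBH4 reduces in the same flask to diol 31.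

**Step 21.** The hydride may over-reduce the γ-lactone, or attack the ring carbonyl of the oxazolidinone because the exocyclic carbonyl is hindered by the α-aryl group. The fallback separates cleavage from reduction; it sets out from 30 and comes back at 31. LiOH/H2O2 (THF–H2O, 0 °C) cleaves the auxiliary from 30 and, after acidification (which recloses any opened lactone), gives the β-hydroxy acid F13. BH3·SMe2 (THF, 0 °C to rt) then reduces the carboxylic acid in preference to the lactone and gives 31.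

## Further compounds

F1 | step 7 | ethyl 2-{2-(benzyloxy)-3-methoxy-5-[(tert-butyldimethylsilyloxy)methyl]phenyl}acetate | CCOC(=O)Cc1cc(CO[Si](C)(C)C(C)(C)C)cc(OC)c1OCc1ccccc1
F2 | step 7 | 2-{2-(benzyloxy)-3-methoxy-5-[(tert-butyldimethylsilyloxy)methyl]phenyl}acetic acid | OC(=O)Cc1cc(CO[Si](C)(C)C(C)(C)C)cc(OC)c1OCc1ccccc1
F3 | step 7 | mixed pivalic anhydride of F2 | CC(C)(C)C(=O)OC(=O)Cc1cc(CO[Si](C)(C)C(C)(C)C)cc(OC)c1OCc1ccccc1
F4 | step 7 | (4S)-4-benzyl-3-(2-{2-(benzyloxy)-3-methoxy-5-[(tert-butyldimethylsilyloxy)methyl]phenyl}acetyl)-1,3-oxazolidin-2-one | O=C(Cc1cc(CO[Si](C)(C)C(C)(C)C)cc(OC)c1OCc1ccccc1)N1[C@@H](Cc2ccccc2)COC1=O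
F5 | step 7 | dibutylboron (Z)-enolate of F4 | CCCCB(CCCC)O/C(=C\c1cc(CO[Si](C)(C)C(C)(C)C)cc(OC)c1OCc1ccccc1)N1[C@@H](Cc2ccccc2)COC1=O
F6 | step 7 | O-dibutylboryl aldolate of F7 | CC(C)(C)[Si](C)(C)OCc1cc(OC)c(OCc2ccccc2)c([C@H](C(=O)N2[C@@H](Cc3ccccc3)COC2=O)[C@H](OB(CCCC)CCCC)c2ccc(OCc3ccccc3)c(OC)c2)c1
F7 | step 7 | (4S)-4-benzyl-3-[(2S,3S)-3-[4-(benzyloxy)-3-methoxyphenyl]-2-{2-(benzyloxy)-3-methoxy-5-[(tert-butyldimethylsilyloxy)methyl]phenyl}-3-hydroxypropanoyl]-1,3-oxazolidin-2-one (syn) | CC(C)(C)[Si](C)(C)OCc1cc(OC)c(OCc2ccccc2)c([C@H](C(=O)N2[C@@H](Cc3ccccc3)COC2=O)[C@H](O)c2ccc(OCc3ccccc3)c(OC)c2)c1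
F8 | step 20 | (4S)-4-[4-(benzyloxy)-3-ethenyl-5-methoxybenzyl]oxolan-2-one | COc1cc(C[C@@H]2COC(=O)C2)cc(C=C)c1OCc1ccccc1
F9 | step 20 | (4S)-4-{4-(benzyloxy)-3-methoxy-5-[(E)-3-(4,4,5,5-tetramethyl-1,3,2-dioxaborolan-2-yl)prop-1-en-1-yl]benzyl}oxolan-2-one | COc1cc(C[C@@H]2COC(=O)C2)cc(/C=C/CB2OC(C)(C)C(C)(C)O2)c1OCc1ccccc1
F10 | step 20 | pinacol borate ester of F11 | COc1cc([C@@H](OB2OC(C)(C)C(C)(C)O2)[C@H](C=C)c2cc(C[C@@H]3COC(=O)C3)cc(OC)c2OCc2ccccc2)ccc1OCc1ccccc1
F11 | step 20 | (4S)-4-{4-(benzyloxy)-3-[(1S,2R)-1-(4-benzyloxy-3-methoxyphenyl)-1-hydroxybut-3-en-2-yl]-5-methoxybenzyl}oxolan-2-one (anti) | COc1cc([C@@H](O)[C@H](C=C)c2cc(C[C@@H]3COC(=O)C3)cc(OC)c2OCc2ccccc2)ccc1OCc1ccccc1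
F12 | step 20 | (2R,3S)-3-[4-(benzyloxy)-3-methoxyphenyl]-2-[2-(benzyloxy)-3-methoxy-5-{[(3S)-5-oxooxolan-3-yl]methyl}phenyl]-3-hydroxypropanal | COc1cc([C@@H](O)[C@H](C=O)c2cc(C[C@@H]3COC(=O)C3)cc(OC)c2OCc2ccccc2)ccc1OCc1ccccc1
F13 | step 21 | (2R,3S)-3-[4-(benzyloxy)-3-methoxyphenyl]-2-[2-(benzyloxy)-3-methoxy-5-{[(3S)-5-oxooxolan-3-yl]methyl}phenyl]-3-hydroxypropanoic acid | COc1cc([C@@H](O)[C@H](C(=O)O)c2cc(C[C@@H]3COC(=O)C3)cc(OC)c2OCc2ccccc2)ccc1OCc1ccccc1
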